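**Target (15): route design built on a CuH-catalysed styrene–anhydride coupling and a C3-controlled quinone methide ring closure**

Ring labels: ring A is the benzo ring (C3a–C7a), ring B the dihydrofuran (O1, C2, C3, C3a, C7a), ring C the 4-hydroxy-3,5-dimethoxyphenyl group on C2. From the SMILES, the target is (2R,3R), with the C2 aryl and C3 methyl trans.

## The problem

The target (15) is a 2,3-dihydro-1-benzofuran in which ring A carries OMe at C7 and an (E)-prop-1-enyl group at C5, and ring B carries a methyl group at C3 and ring C at C2, trans, (2R,3R). The two C6C3 halves differ (guaiacyl-type ring A, syringyl-type ring C), so a plan that dimerises two propenylphenols faces a cross-selectivity problem on top of the stereochemical one. The two stereocentres are not equal: C2 is a benzylic ether carbon para to the free C4'–OH of ring C, so the C2–O1 bond ionises reversibly through a para-quinone methide and C2 settles trans to whatever C3 dictates, whereas C3 has no such correction mechanism. The task is therefore to set C3 (R) by reagent control and let C3 control C2. C3 is a methine that bears a methyl group, ring A and the oxygenated benzylic carbon C2 with ring C, which is the pattern formed when a ring A vinyl group undergoes Markovnikov hydrometallation and the benzylic metal is acylated by a ring C aroyl donor. This pattern, together with the self-correcting C2–O1 bond, is the feature the key step uses. Sensitive groups are the (E)-propenyl styrene (acid, hydride, hydrogenation, metal-hydride isomerisation), the electron-rich free phenol, and the C2–O1 bond, whose opening can be followed by loss of H3 to a stilbene, which would erase C3.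

## Retrosynthesis

**C5–propenyl bond.** 15 is cut to aryl bromide 13 and the (E)-propenyl boronate 14. This keeps the styrene out of every hydride and acid step and buys the E geometry ready-made. The forward Suzuki coupling must only tolerate a free phenol and must not open ring B.

**O1–C2 bond (ring B).** 13 is cut back through quinone methide 12 and triol 11 to the bis-acetal-protected alcohol 10. Cutting here, not at C3–C3a, makes the ring closure stereoconvergent: whatever the carbinol configuration of 10, ionisation and 5-exo capture by the ring A phenol should give the trans ring under control of C3. Precursor 10 therefore needs to be single only at the future C3. The forward step needs acid strong enough to remove both acetals and ionise the carbinol, and capture by oxygen faster than proton loss from C3.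

**C2–C3 bond (key cut).** 10 is cut, through silyl ether 9 and ketone 8, into styrene 3 and anhydride 7. The neighbouring cuts are weaker: a C3–C3a cut (α-arylation of a propiophenone) needs an ortho-metallated ring A and leaves a racemisation-prone ketone to be isolated, and a C2–ring C cut (aryl metal plus aldehyde) needs a preformed chiral α-aryl aldehyde. The chosen cut makes the C3 methyl from the terminal vinyl carbon and C2 from a carboxyl carbon, so both precursors are one or two steps from catalogue arenes and carry no stereocentre. The forward reaction must join the two rings, fix C3 as R by catalyst control, and deliver the carbinol oxidation level at C2. A CuH-catalysed reductive coupling of a vinyl arene with an aryl anhydride does all three in one operation.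

**Styrene 3.** 3 comes from aldehyde 2 by methylenation, and 2 from the commercial bromo-ortho-vanillin 1 by acetal protection. The bromine of 1 already sits para to the phenol oxygen, where the propenyl group is needed.

**Anhydride 7.** 7 is made by joining two molecules of acid 6 with loss of water. Acid 6 comes from syringic acid 4 by double alkylation to ester 5 and selective ester hydrolysis. The same acetal group is used on both phenols so that one acid treatment frees both and triggers ring closure.

## Roads not taken

**Alternative 1:** Cut C3–C3a and O1–C2 together, as in the biosynthesis (the most obvious plan). One-electron oxidation of isoeugenol A1 with 2,6-dimethoxy-4-[(E)-prop-1-enyl]phenol A2 (Ag2O or peroxidase/H2O2) would give racemic trans product A3 in one step. A1 also couples with itself to give A4 and other β–β and β–O dimers, and nothing controls the face of either radical, so A3 is racemic and mixed with isomers. A resolution would discard at least half. The chosen plan gets cross-selectivity from two different functional groups and absolute configuration from a catalyst.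

**Alternative 2:** Cut C2–C3 by carbene C–H insertion. Hydrazone A5, oxidised in situ with MnO2 and decomposed by a chiral dirhodium tetracarboxylate such as Rh2(PTAD)4 (one enantiomer, chosen to deliver the 3R series), would insert its carbene carbon into the benzylic C–H of the ether to give cis-dihydrobenzofuran A6, which then needs epimerisation at C2. Rings A and C are joined earlier by an ether synthesis, so the key step adds no convergence. The methyl-bearing carbene has an adjacent C–H, and a 1,2-hydride shift to a vinyl arene competes. The cis outcome costs a separate inversion step. The chosen key step starts from smaller pieces and needs no diazo chemistry.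

**Alternative 3:** Cut O1–C2 first, then C3–C3a. Allylic etherification of carbonate A7 with iodophenol A8 ([Ir(cod)Cl]2, chiral phosphoramidite) would give branched ether A9. A 5-exo aryl radical cyclisation (Bu3SnH, AIBN) would then give trans product A10 and cis product A11, with the methyl arising from the vinyl terminus. Here C2 is set by the catalyst and C3 only by substrate bias, which inverts the natural order of control. A11 cannot be repaired, because epimerising its labile C2 would carry the C3 error into the antipodal trans series and lower the enantiomeric purity. The route also needs a hindered 2,6-disubstituted phenoxide as nucleophile, two different halogens on ring A, and three steps to reach A7.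

Key step: step 5

Assumption: the sense of induction in step 5 is assigned by analogy and written for (R,R)-Ph-BPE; if that ligand delivers the 2S series, its commercial mirror image is used and nothing else changes.

## Route

Step 1
Reactants: 1 5-bromo-2-hydroxy-3-methoxybenzaldehyde
Product: 2 5-bromo-3-methoxy-2-(methoxymethoxy)benzaldehyde
Conditions: MOMCl (1.5 equiv), i-Pr2NEt (2 equiv), CH2Cl2, 0 °C to rt
Reagents that add atoms: chloromethyl methyl ether, COCCl
Why: O-alkylation of the phenoxide with an α-chloro ether gives the acetal; the aldehyde and aryl bromide are inert, and the group blocks the phenol during the ylide and CuH steps.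

Step 2
Reactants: 2 5-bromo-3-methoxy-2-(methoxymethoxy)benzaldehyde
Product: 3 5-bromo-1-ethenyl-3-methoxy-2-(methoxymethoxy)benzene
Conditions: Ph3PCH3Br (1.3 equiv), KOt-Bu (1.25 equiv), THF, 0 °C to rt
Reagents that add atoms: methyltriphenylphosphonium bromide, C[P+](c1ccccc1)(c1ccccc1)c1ccccc1.[Br-]
Why: Wittig methylenation of an aryl aldehyde; the non-stabilised ylide does not touch the aryl bromide or the acetal.

Step 3
Reactants: 4 4-hydroxy-3,5-dimethoxybenzoic acid (syringic acid)
Product: 6 3,5-dimethoxy-4-(methoxymethoxy)benzoic acid, via methoxymethyl ester 5 (not isolated)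
Conditions: MOMCl (2.5 equiv), i-Pr2NEt (3 equiv), CH2Cl2, 0 °C to rt; then LiOH (3 equiv), THF/H2O, rt; 1 M HCl to pH 4, 0 °C
Reagents that add atoms: chloromethyl methyl ether, COCCl; lithium hydroxide, [Li+].[OH-]
Why: Phenoxide and carboxylate are both alkylated; hydroxide then cleaves only the ester by acyl substitution (one carboxyl oxygen comes from hydroxide), and the aryl acetal survives base and brief cold acidification.

Step 4
Reactants: 6 3,5-dimethoxy-4-(methoxymethoxy)benzoic acid (2 equiv)
Product: 7 3,5-dimethoxy-4-(methoxymethoxy)benzoic anhydride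
Conditions: DCC (1 equiv for 2 equiv of 6), CH2Cl2, 0 °C to rt; filtration of the urea
Reagents that add atoms: second molecule of 3,5-dimethoxy-4-(methoxymethoxy)benzoic acid (6), OC(=O)c1cc(OC)c(OCOC)c(OC)c1
Why: Carbodiimide dehydration that joins two molecules of 6: DCC activates one as its O-acylisourea, the carboxylate of the second attacks it, and the water lost is taken up as the urea; one equivalent of DCC for two of acid stops at the symmetrical anhydride, and the neutral conditions keep the acetal.

Step 5
Reactants: 3 5-bromo-1-ethenyl-3-methoxy-2-(methoxymethoxy)benzene; 7 3,5-dimethoxy-4-(methoxymethoxy)benzoic anhydride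
Product: 10 (1R,2R)-2-[5-bromo-3-methoxy-2-(methoxymethoxy)phenyl]-1-[3,5-dimethoxy-4-(methoxymethoxy)phenyl]propan-1-ol, via ketone 8 (not isolated), via silyl ether 9 (not isolated)
Conditions: Cu(OAc)2 (5 mol %), (R,R)-Ph-BPE (5.5 mol %), (MeO)2MeSiH (4 equiv), 7 (1.2 equiv), THF, 40 °C; then MeOH, NH4F (cat.), rt
Reagents that add atoms: none
Why: This is the CuH-catalysed enantioselective reductive coupling of a vinyl arene with a symmetrical aryl carboxylic anhydride, a reaction type established for styrenes and benzoic anhydrides. Cu(OAc)2, the bisphospholane and the silane form a ligated CuH (monovalent copper) that adds across the vinyl group of 3 in the Markovnikov sense: hydrogen goes to the terminal carbon, which becomes the C3 methyl, and copper to the benzylic carbon, stabilised by ring A. The C2-symmetric ligand selects the alkene face, which fixes the future C3 as R. The benzylic copper species acylates 7 with retention to give ketone 8 and a copper carboxylate, which the silane returns to the hydride; this forms the C2–C3 bond and joins rings A and C. In a second, slower cycle the same hydride reduces 8 to the alkoxide, held as silyl ether 9, and methanolysis frees 10. Hydride delivery anti to the α-aryl group should favour 1R, but this carbinol centre is erased in step 6 and any 1S epimer is carried along; no ring is closed here. The step needs styrene hydrocupration to outrun direct reduction of 7 (fast insertion with this ligand, slight excess of 7), reduction of 8 to outrun its enolisation (no free base is present, only copper carboxylate and silyl species), and an untouched aryl bromide (the phosphine-ligated CuH does not insert into Ar–Br at 40 °C).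

Step 6
Reactants: 10 (1R,2R)-2-[5-bromo-3-methoxy-2-(methoxymethoxy)phenyl]-1-[3,5-dimethoxy-4-(methoxymethoxy)phenyl]propan-1-ol
Product: 13 4-[(2R,3R)-5-bromo-7-methoxy-3-methyl-2,3-dihydro-1-benzofuran-2-yl]-2,6-dimethoxyphenol, via triol 11 (not isolated), via quinone methide 12 (not isolated)
Conditions: 3 M aq HCl/THF (1:4), 45 °C
Reagents that add atoms: none
Why: Acetal hydrolysis frees both phenols (11); the 4-hydroxy-3,5-dimethoxybenzylic alcohol then ionises reversibly to the protonated para-quinone methide 12, which the ring A phenol captures by 5-exo oxa-1,6-addition. Because ionisation is reversible and C3 is not touched, both carbinol epimers and any cis product should funnel to the trans (2R,3R) ring, where aryl and methyl avoid eclipsing; C3 controls C2.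

Step 7
Reactants: 13 4-[(2R,3R)-5-bromo-7-methoxy-3-methyl-2,3-dihydro-1-benzofuran-2-yl]-2,6-dimethoxyphenol; 14 4,4,5,5-tetramethyl-2-[(1E)-prop-1-en-1-yl]-1,3,2-dioxaborolane
Product: 15 4-[(2R,3R)-7-methoxy-3-methyl-5-[(1E)-prop-1-en-1-yl]-2,3-dihydro-1-benzofuran-2-yl]-2,6-dimethoxyphenol
Conditions: Pd(OAc)2 (3 mol %), SPhos (6 mol %), K3PO4 (3 equiv), 14 (1.5 equiv), THF/H2O (10:1), 45 °C
Reagents that add atoms: none
Why: Suzuki–Miyaura coupling at the only C–Br bond; the alkenyl boronate transfers with retention of E geometry, the free phenol is tolerated as its phenoxide, and the low temperature is chosen to avoid base-induced opening of the C2–O1 bond.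

## Compound list

1 | 5-bromo-2-hydroxy-3-methoxybenzaldehyde | O=Cc1cc(Br)cc(OC)c1O | starting material
2 | 5-bromo-3-methoxy-2-(methoxymethoxy)benzaldehyde | O=Cc1cc(Br)cc(OC)c1OCOC | intermediate
3 | 5-bromo-1-ethenyl-3-methoxy-2-(methoxymethoxy)benzene | C=Cc1cc(Br)cc(OC)c1OCOC | intermediate
4 | 4-hydroxy-3,5-dimethoxybenzoic acid (syringic acid) | OC(=O)c1cc(OC)c(O)c(OC)c1 | starting material
5 | methoxymethyl 3,5-dimethoxy-4-(methoxymethoxy)benzoate | COCOC(=O)c1cc(OC)c(OCOC)c(OC)c1 | intermediate
6 | 3,5-dimethoxy-4-(methoxymethoxy)benzoic acid | OC(=O)c1cc(OC)c(OCOC)c(OC)c1 | intermediate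
7 | 3,5-dimethoxy-4-(methoxymethoxy)benzoic anhydride | O=C(OC(=O)c1cc(OC)c(OCOC)c(OC)c1)c1cc(OC)c(OCOC)c(OC)c1 | intermediate
8 | (2R)-2-[5-bromo-3-methoxy-2-(methoxymethoxy)phenyl]-1-[3,5-dimethoxy-4-(methoxymethoxy)phenyl]propan-1-one | Brc1cc(OC)c(OCOC)c(c1)[C@@H](C)C(=O)c1cc(OC)c(OCOC)c(OC)c1 | intermediate
9 | [(1R,2R)-2-[5-bromo-3-methoxy-2-(methoxymethoxy)phenyl]-1-[3,5-dimethoxy-4-(methoxymethoxy)phenyl]propoxy](dimethoxy)methylsilane | Brc1cc(OC)c(OCOC)c(c1)[C@@H](C)[C@@H](O[Si](C)(OC)OC)c1cc(OC)c(OCOC)c(OC)c1 | intermediate
10 | (1R,2R)-2-[5-bromo-3-methoxy-2-(methoxymethoxy)phenyl]-1-[3,5-dimethoxy-4-(methoxymethoxy)phenyl]propan-1-ol (expected major carbinol epimer; the 1S epimer is carried along) | Brc1cc(OC)c(OCOC)c(c1)[C@@H](C)[C@@H](O)c1cc(OC)c(OCOC)c(OC)c1 | intermediate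
11 | (1R,2R)-2-(5-bromo-2-hydroxy-3-methoxyphenyl)-1-(4-hydroxy-3,5-dimethoxyphenyl)propan-1-ol | Brc1cc(OC)c(O)c(c1)[C@@H](C)[C@@H](O)c1cc(OC)c(O)c(OC)c1 | intermediate
12 | 4-[(2S)-2-(5-bromo-2-hydroxy-3-methoxyphenyl)propylidene]-2,6-dimethoxycyclohexa-2,5-dien-1-one (descriptor changes by priority only; the centre is untouched) | Brc1cc(OC)c(O)c(c1)[C@@H](C)C=C1C=C(OC)C(=O)C(OC)=C1 | intermediate
13 | 4-[(2R,3R)-5-bromo-7-methoxy-3-methyl-2,3-dihydro-1-benzofuran-2-yl]-2,6-dimethoxyphenol | Brc1cc(OC)c2c(c1)[C@@H](C)[C@H](c1cc(OC)c(O)c(OC)c1)O2 | intermediate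
14 | 4,4,5,5-tetramethyl-2-[(1E)-prop-1-en-1-yl]-1,3,2-dioxaborolane | C/C=C/B1OC(C)(C)C(C)(C)O1 | starting material
15 | 4-[(2R,3R)-7-methoxy-3-methyl-5-[(1E)-prop-1-en-1-yl]-2,3-dihydro-1-benzofuran-2-yl]-2,6-dimethoxyphenol | C/C=C/c1cc(OC)c2c(c1)[C@@H](C)[C@H](c1cc(OC)c(O)c(OC)c1)O2 | target

## Step count and risk

Total steps: 7. Longest linear sequence: 5 steps (steps 1, 2, 5, 6, 7 from 1; equally steps 3, 4, 5, 6, 7 from 4).

**Step 5 (key step).** The most likely failure is consumption of the anhydride by direct hydride reduction before the benzylic copper species can acylate it. The electron-rich aroyl group is a slow electrophile, and the ortho acetal of 3 may slow or misdirect hydrocupration by chelation. Either effect would show as reduced styrene or lowered facial selectivity. The fallback separates the asymmetric event from the ring-joining event and sets out from 3. Rhodium-catalysed asymmetric hydroformylation (Rh(acac)(CO)2, a chiral bisphospholane or bis-diazaphospholane ligand, CO/H2, toluene, 60 °C) should give the branched aldehyde (2R)-2-[5-bromo-3-methoxy-2-(methoxymethoxy)phenyl]propanal F1. Separately, commercial 4-bromo-2,6-dimethoxyphenol is protected (MOMCl, i-Pr2NEt) to 5-bromo-1,3-dimethoxy-2-(methoxymethoxy)benzene F2. F2 is converted with n-BuLi at −78 °C into [3,5-dimethoxy-4-(methoxymethoxy)phenyl]lithium F3, to which F1 is added at −78 °C, followed by a water quench. The product is 10 as a mixture of carbinol epimers, which step 6 accepts, so the fallback rejoins the route at 10.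

**Step 6.** The main danger is proton loss from C3 of the benzylic cation or of 12 to give a stilbene, which would destroy the only reagent-set stereocentre; repeated reversible ring opening under acid raises that chance. A second danger is electrophilic attack of released formaldehyde on the electron-rich rings. The fallback closes the ring under base and sets out from 10. The acetals are removed with ZnBr2/n-PrSH in CH2Cl2 at 0 °C, a cleavage that is over in minutes, and triol 11 is isolated. Acetylation (Ac2O, pyridine) gives (1R,2R)-1-[4-(acetyloxy)-3,5-dimethoxyphenyl]-2-[2-(acetyloxy)-5-bromo-3-methoxyphenyl]propyl acetate F4. K2CO3 in MeOH at 0 °C then removes the two aryl acetates to give (1R,2R)-2-(5-bromo-2-hydroxy-3-methoxyphenyl)-1-(4-hydroxy-3,5-dimethoxyphenyl)propyl acetate F5. The para-phenoxide of F5 expels the benzylic acetate to form 12, and the ortho-phenoxide closes it to 13, where the fallback rejoins the route.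

**Step 7.** With the ring C phenol deprotonated, warm base can open the C2–O1 bond to the quinone methide, and tautomerisation to a stilbene would then cost material and C3 integrity. Oxidative addition into the electron-rich C–Br bond may also be slow, and a palladium hydride could erode the E geometry. The fallback changes the order of events so that the coupling is done while no free phenol and no ring B are present; it sets out from 10. Suzuki coupling of 10 with 14 under the step 7 conditions should give (1R,2R)-1-[3,5-dimethoxy-4-(methoxymethoxy)phenyl]-2-{3-methoxy-2-(methoxymethoxy)-5-[(1E)-prop-1-en-1-yl]phenyl}propan-1-ol F6. Brief treatment with the step 6 acid at a lower temperature (the propenyl group is acid-sensitive) then passes through triol (1R,2R)-2-{2-hydroxy-3-methoxy-5-[(1E)-prop-1-en-1-yl]phenyl}-1-(4-hydroxy-3,5-dimethoxyphenyl)propan-1-ol F7 and quinone methide 4-[(2S)-2-{2-hydroxy-3-methoxy-5-[(1E)-prop-1-en-1-yl]phenyl}propylidene]-2,6-dimethoxycyclohexa-2,5-dien-1-one F8, and rejoins the route at 15.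

## Further compounds

F1 | step 5 | (2R)-2-[5-bromo-3-methoxy-2-(methoxymethoxy)phenyl]propanal | Brc1cc(OC)c(OCOC)c(c1)[C@@H](C)C=O
F2 | step 5 | 5-bromo-1,3-dimethoxy-2-(methoxymethoxy)benzene | COCOc1c(OC)cc(Br)cc1OC
F3 | step 5 | [3,5-dimethoxy-4-(methoxymethoxy)phenyl]lithium | [Li]c1cc(OC)c(OCOC)c(OC)c1
F4 | step 6 | (1R,2R)-1-[4-(acetyloxy)-3,5-dimethoxyphenyl]-2-[2-(acetyloxy)-5-bromo-3-methoxyphenyl]propyl acetate | Brc1cc(OC)c(OC(C)=O)c(c1)[C@@H](C)[C@@H](OC(C)=O)c1cc(OC)c(OC(C)=O)c(OC)c1
F5 | step 6 | (1R,2R)-2-(5-bromo-2-hydroxy-3-methoxyphenyl)-1-(4-hydroxy-3,5-dimethoxyphenyl)propyl acetate | Brc1cc(OC)c(O)c(c1)[C@@H](C)[C@@H](OC(C)=O)c1cc(OC)c(O)c(OC)c1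
F6 | step 7 | (1R,2R)-1-[3,5-dimethoxy-4-(methoxymethoxy)phenyl]-2-{3-methoxy-2-(methoxymethoxy)-5-[(1E)-prop-1-en-1-yl]phenyl}propan-1-ol | C/C=C/c1cc(OC)c(OCOC)c(c1)[C@@H](C)[C@@H](O)c1cc(OC)c(OCOC)c(OC)c1
F7 | step 7 | (1R,2R)-2-{2-hydroxy-3-methoxy-5-[(1E)-prop-1-en-1-yl]phenyl}-1-(4-hydroxy-3,5-dimethoxyphenyl)propan-1-ol | C/C=C/c1cc(OC)c(O)c(c1)[C@@H](C)[C@@H](O)c1cc(OC)c(O)c(OC)c1
F8 | step 7 | 4-[(2S)-2-{2-hydroxy-3-methoxy-5-[(1E)-prop-1-en-1-yl]phenyl}propylidene]-2,6-dimethoxycyclohexa-2,5-dien-1-one | C/C=C/c1cc(OC)c(O)c(c1)[C@@H](C)C=C1C=C(OC)C(=O)C(OC)=C1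
A1 | alternative 1 | isoeugenol, 2-methoxy-4-[(1E)-prop-1-en-1-yl]phenol | C/C=C/c1ccc(O)c(OC)c1
A2 | alternative 1 | 2,6-dimethoxy-4-[(1E)-prop-1-en-1-yl]phenol | C/C=C/c1cc(OC)c(O)c(OC)c1
A3 | alternative 1 | racemic trans form of the target (both enantiomers) | C/C=C/c1cc(OC)c2c(c1)[C@@H](C)[C@H](c1cc(OC)c(O)c(OC)c1)O2.C/C=C/c1cc(OC)c2c(c1)[C@H](C)[C@@H](c1cc(OC)c(O)c(OC)c1)O2
A4 | alternative 1 | racemic trans-dehydrodiisoeugenol (isoeugenol homodimer, both enantiomers) | C/C=C/c1cc(OC)c2c(c1)[C@@H](C)[C@H](c1ccc(O)c(OC)c1)O2.C/C=C/c1cc(OC)c2c(c1)[C@H](C)[C@@H](c1ccc(O)c(OC)c1)O2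
A5 | alternative 2 | 1-{5-bromo-2-[[3,5-dimethoxy-4-(methoxymethoxy)phenyl]methoxy]-3-methoxyphenyl}ethan-1-one hydrazone | CC(=NN)c1cc(Br)cc(OC)c1OCc1cc(OC)c(OCOC)c(OC)c1
A6 | alternative 2 | (2S,3R)-5-bromo-2-[3,5-dimethoxy-4-(methoxymethoxy)phenyl]-7-methoxy-3-methyl-2,3-dihydro-1-benzofuran (cis) | Brc1cc(OC)c2c(c1)[C@@H](C)[C@@H](c1cc(OC)c(OCOC)c(OC)c1)O2
A7 | alternative 3 | (2E)-3-[3,5-dimethoxy-4-(methoxymethoxy)phenyl]prop-2-en-1-yl methyl carbonate | COC(=O)OC/C=C/c1cc(OC)c(OCOC)c(OC)c1
A8 | alternative 3 | 4-bromo-2-iodo-6-methoxyphenol | Oc1c(I)cc(Br)cc1OC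
A9 | alternative 3 | 5-bromo-2-{[(1R)-1-[3,5-dimethoxy-4-(methoxymethoxy)phenyl]prop-2-en-1-yl]oxy}-1-iodo-3-methoxybenzene | C=C[C@H](c1cc(OC)c(OCOC)c(OC)c1)Oc1c(I)cc(Br)cc1OC
A10 | alternative 3 | (2R,3R)-5-bromo-2-[3,5-dimethoxy-4-(methoxymethoxy)phenyl]-7-methoxy-3-methyl-2,3-dihydro-1-benzofuran (trans) | Brc1cc(OC)c2c(c1)[C@@H](C)[C@H](c1cc(OC)c(OCOC)c(OC)c1)O2
A11 | alternative 3 | (2R,3S)-5-bromo-2-[3,5-dimethoxy-4-(methoxymethoxy)phenyl]-7-methoxy-3-methyl-2,3-dihydro-1-benzofuran (cis) | Brc1cc(OC)c2c(c1)[C@H](C)[C@H](c1cc(OC)c(OCOC)c(OC)c1)O2
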